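**Plan**

- Retrosynthesis opens the only ring (cyclopentane C8–C9–C10–C11–C12) at C11–C12. This works because C11 is a ring carbinol carbon bonded to C12 and C13–C14 is saturated: a C11 ketyl can add to a C12=C13 alkene, and C13 then needs only a hydrogen.
- The open-chain aldehyde is cut at C12=C13 (Julia–Kocienski) into a C1–C12 aldehyde and a C13–C20 sulfone. The C1–C12 piece is cut at C8–C9 (Evans syn aldol) into an azelaic half-ester imide and a C9–C11 aldehyde.
- Forward order: acylation, aldol (C8–C9), auxiliary to C12 aldehyde, olefination (C12=C13), unmasking and oxidation of C11, SmI2 5-exo ring closure (C11–C12), then protecting-group exchange, oxidation of C9 and hydrogenolysis.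
- Stereochemistry: C8 and the temporary C9 centre come from (S)-4-benzyloxazolidin-2-one in the aldol. C15 comes from (S)-oct-1-en-3-ol. C11 and C12 come from the chair-like cyclisation transition state steered by C8 and C9.
- The upper chain is carried saturated from the start, so C12=C13 is the only alkene in the cyclisation substrate. C9 is a bulky silyl ether during ring closure and becomes the ketone late. The last step is a neutral hydrogenolysis.

Key step: step 14

Remark: atom labels C1–C20 follow prostaglandin numbering (C1 carboxyl carbon, C8–C12 ring carbons, C15 side-chain carbinol), also in open-chain intermediates. The geometry of C12=C13 is lost on ring closure, so it affects only the transition state. Monomethyl azelate, (S)-4-benzyloxazolidin-2-one, mono-PMB propane-1,3-diol and (S)-oct-1-en-3-ol are taken as purchased.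

**Route**

Step 1
Reactants: 1 9-methoxy-9-oxononanoic acid (monomethyl azelate); 2 (4S)-4-benzyl-1,3-oxazolidin-2-one
Product: 4 methyl 9-[(4S)-4-benzyl-2-oxo-1,3-oxazolidin-3-yl]-9-oxononanoate, via mixed pivalic anhydride 3 (not isolated)
Conditions: PivCl, Et3N, THF, −20 °C; then 2, LiCl, −20 °C → rt
Reagents that add atoms: none
Why: N-acylation of the oxazolidinone through a mixed pivalic anhydride is a standard way to load an acid onto the auxiliary, and the distal methyl ester is not touched because only the unhindered anhydride carbonyl is attacked.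

Step 2
Reactants: 5 3-[(4-methoxybenzyl)oxy]propan-1-ol
Product: 6 3-[(4-methoxybenzyl)oxy]propanal
Conditions: TEMPO (2,2,6,6-tetramethylpiperidin-1-oxyl, cat.), PhI(OAc)2, CH2Cl2, rt
Reagents that add atoms: none
Why: the oxoammonium (TEMPO) oxidation stops at the aldehyde and is mild enough for the PMB ether and for an elimination-prone β-alkoxy aldehyde, which is used directly.

Step 3
Reactants: 4 methyl 9-[(4S)-4-benzyl-2-oxo-1,3-oxazolidin-3-yl]-9-oxononanoate; 6 3-[(4-methoxybenzyl)oxy]propanal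
Product: 8 methyl (8S,9R)-8-{[(4S)-4-benzyl-2-oxo-1,3-oxazolidin-3-yl]carbonyl}-9-hydroxy-11-[(4-methoxybenzyl)oxy]undecanoate, via dibutylboron (Z)-enolate 7 (not isolated)
Conditions: Bu2BOTf, iPr2NEt, CH2Cl2, −78 → 0 °C; then 6, −78 → 0 °C; pH 7 buffer, MeOH, H2O2, 0 °C
Reagents that add atoms: none
Why: in the Evans syn aldol the (Z)-boron enolate reacts through a closed six-membered chair transition state on the face away from the auxiliary benzyl group, which sets C8 (S) and C9 (R) together, the arrangement that places the C8 chain and the C9 oxygen trans on the later ring.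

Step 4
Reactants: 8 methyl (8S,9R)-8-{[(4S)-4-benzyl-2-oxo-1,3-oxazolidin-3-yl]carbonyl}-9-hydroxy-11-[(4-methoxybenzyl)oxy]undecanoate
Product: 9 methyl (8S,9R)-8-{[(4S)-4-benzyl-2-oxo-1,3-oxazolidin-3-yl]carbonyl}-9-[(tert-butyldimethylsilyl)oxy]-11-[(4-methoxybenzyl)oxy]undecanoate
Conditions: TBSOTf, 2,6-lutidine, CH2Cl2, −78 → 0 °C
Reagents that add atoms: tert-butyldimethylsilyl triflate, CC(C)(C)[Si](C)(C)OS(=O)(=O)C(F)(F)F
Why: silylation of an aldol hydroxyl with a silyl triflate and a hindered pyridine base is routine, causes neither retro-aldol nor loss of the PMB ether, and installs the bulky non-chelating C9 group wanted in the ring closure.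

Step 5
Reactants: 9 methyl (8S,9R)-8-{[(4S)-4-benzyl-2-oxo-1,3-oxazolidin-3-yl]carbonyl}-9-[(tert-butyldimethylsilyl)oxy]-11-[(4-methoxybenzyl)oxy]undecanoate
Product: 10 methyl (8R,9R)-9-[(tert-butyldimethylsilyl)oxy]-8-(hydroxymethyl)-11-[(4-methoxybenzyl)oxy]undecanoate
Conditions: NaBH4, THF/H2O, 0 °C → rt
Reagents that add atoms: none
Why: borohydride reduction of an N-acyloxazolidinone in aqueous THF reduces the activated imide carbonyl to the primary alcohol and releases the auxiliary, while an unactivated methyl ester should react far more slowly under these conditions.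

Step 6
Reactants: 10 methyl (8R,9R)-9-[(tert-butyldimethylsilyl)oxy]-8-(hydroxymethyl)-11-[(4-methoxybenzyl)oxy]undecanoate
Product: 11 methyl (8S,9R)-9-[(tert-butyldimethylsilyl)oxy]-8-formyl-11-[(4-methoxybenzyl)oxy]undecanoate
Conditions: Dess–Martin periodinane, pyridine, CH2Cl2, 0 °C → rt
Reagents that add atoms: none
Why: Dess–Martin oxidation under buffered non-basic conditions should give the α-branched aldehyde without epimerising C8 or eliminating the β-silyloxy group.

Step 7
Reactants: 12 (3S)-oct-1-en-3-ol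
Product: 13 {[(3S)-oct-1-en-3-yloxy]methyl}benzene
Conditions: NaH, BnBr, Bu4NI (cat.), THF, 0 °C → rt
Reagents that add atoms: benzyl bromide, BrCc1ccccc1
Why: Williamson etherification of the alkoxide does not touch the stereocentre that becomes C15 and gives an ether that survives every step up to the final hydrogenolysis.

Step 8
Reactants: 13 {[(3S)-oct-1-en-3-yloxy]methyl}benzene
Product: 15 (3S)-3-(benzyloxy)octan-1-ol, via B-alkyl-9-borabicyclononane 14 (not isolated)
Conditions: 9-BBN, THF, 0 °C → rt; then NaOH, H2O2, 0 °C → rt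
Reagents that add atoms: hydrogen peroxide, OO
Why: hydroboration–oxidation with the bulky borane places boron on the terminal carbon of the monosubstituted alkene (anti-Markovnikov), and oxidation then gives the primary alcohol with the carbinol centre untouched.

Step 9
Reactants: 15 (3S)-3-(benzyloxy)octan-1-ol
Product: 16 5-{[(3S)-3-(benzyloxy)octyl]sulfanyl}-1-phenyl-1H-tetrazole
Conditions: 1-phenyl-1H-tetrazole-5-thiol, PPh3, DIAD, THF, 0 °C → rt
Reagents that add atoms: 1-phenyl-1H-tetrazole-5-thiol, Sc1nnnn1-c1ccccc1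
Why: Mitsunobu thioetherification of an unhindered primary alcohol with the acidic heteroaryl thiol is the usual entry to Julia–Kocienski sulfones.

Step 10
Reactants: 16 5-{[(3S)-3-(benzyloxy)octyl]sulfanyl}-1-phenyl-1H-tetrazole
Product: 17 5-{[(3S)-3-(benzyloxy)octyl]sulfonyl}-1-phenyl-1H-tetrazole
Conditions: (NH4)6Mo7O24·4H2O (cat.), 30% H2O2, EtOH, 0 °C → rt
Reagents that add atoms: hydrogen peroxide, OO
Why: molybdate-catalysed peroxide oxidation takes the sulfide to the sulfone and leaves the benzyl ether alone.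

Step 11
Reactants: 17 5-{[(3S)-3-(benzyloxy)octyl]sulfonyl}-1-phenyl-1H-tetrazole; 11 methyl (8S,9R)-9-[(tert-butyldimethylsilyl)oxy]-8-formyl-11-[(4-methoxybenzyl)oxy]undecanoate
Product: 19 methyl (8R,9R)-8-[(1E,4S)-4-(benzyloxy)non-1-en-1-yl]-9-[(tert-butyldimethylsilyl)oxy]-11-[(4-methoxybenzyl)oxy]undecanoate, via potassium sulfonyl carbanion 18 (not isolated)
Conditions: KN(SiMe3)2, DME, −60 °C; then 11, −60 °C → rt; NH4Cl (aq)
Reagents that add atoms: none
Why: in the Julia–Kocienski olefination the pre-formed sulfonyl carbanion adds to the α-branched aldehyde and Smiles rearrangement with loss of SO2 should give mainly the (E)-C12=C13 alkene, while the low temperature protects C8 from epimerisation.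

Step 12
Reactants: 19 methyl (8R,9R)-8-[(1E,4S)-4-(benzyloxy)non-1-en-1-yl]-9-[(tert-butyldimethylsilyl)oxy]-11-[(4-methoxybenzyl)oxy]undecanoate
Product: 20 methyl (8R,9R)-8-[(1E,4S)-4-(benzyloxy)non-1-en-1-yl]-9-[(tert-butyldimethylsilyl)oxy]-11-hydroxyundecanoate
Conditions: DDQ, CH2Cl2/pH 7 buffer, 0 °C
Reagents that add atoms: none
Why: oxidative cleavage of the electron-rich PMB ether by DDQ is selective over the plain benzyl ether, the silyl ether and the alkene.

Step 13
Reactants: 20 methyl (8R,9R)-8-[(1E,4S)-4-(benzyloxy)non-1-en-1-yl]-9-[(tert-butyldimethylsilyl)oxy]-11-hydroxyundecanoate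
Product: 21 methyl (8R,9R)-8-[(1E,4S)-4-(benzyloxy)non-1-en-1-yl]-9-[(tert-butyldimethylsilyl)oxy]-11-oxoundecanoate
Conditions: Dess–Martin periodinane, pyridine, CH2Cl2, 0 °C → rt
Reagents that add atoms: none
Why: Dess–Martin oxidation of the primary alcohol gives the β-silyloxy aldehyde under neutral conditions that avoid β-elimination, and the aldehyde is used at once.

Step 14
Reactants: 21 methyl (8R,9R)-8-[(1E,4S)-4-(benzyloxy)non-1-en-1-yl]-9-[(tert-butyldimethylsilyl)oxy]-11-oxoundecanoate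
Product: 22 methyl 7-[(1R,2R,3R,5R)-2-[(3S)-3-(benzyloxy)octyl]-5-[(tert-butyldimethylsilyl)oxy]-3-hydroxycyclopentyl]heptanoate
Conditions: SmI2, HMPA, t-BuOH, THF, −78 → 0 °C; 21 added slowly at high dilution
Reagents that add atoms: none
Why: SmI2 (divalent samarium), made strongly reducing by HMPA, transfers one electron to the C11 aldehyde, the samarium-bound ketyl radical anion adds to C12 of the (E)-C12=C13 alkene, and the secondary C13 radical is reduced by a second SmI2 and protonated by t-BuOH, so that C13 simply becomes CH2. The closest known reaction type is the SmI2/HMPA reductive ketyl–olefin cyclisation of δ,ε-unsaturated aldehydes and ketones onto unactivated alkenes, which delivers trans-2-alkylcyclopentanols. The cyclopentane ring C8–C9–C10–C11–C12 closes in the 5-exo-trig mode through a chair-like transition state. C12 is set by that chair, in which the C8 heptanoate chain and the C9 silyl ether (trans to each other from step 3) both sit pseudo-equatorial, so the new C12–C13 bond comes out trans to the C8 chain; C11 is set by the bulky HMPA-solvated O–Sm group, which turns away from the alkene terminus and ends trans to the C12 chain. The step needs ring closure to win over pinacol dimerisation and plain reduction of the aldehyde and needs the 8,12-trans/11,12-trans isomer: slow addition of 21 to excess reagent at high dilution, the absence of any other alkene or of a β-leaving group at C13, and the non-chelating OTBS group at C9 should secure this.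

Step 15
Reactants: 22 methyl 7-[(1R,2R,3R,5R)-2-[(3S)-3-(benzyloxy)octyl]-5-[(tert-butyldimethylsilyl)oxy]-3-hydroxycyclopentyl]heptanoate
Product: 23 methyl 7-[(1R,2R,3R,5R)-2-[(3S)-3-(benzyloxy)octyl]-3-[(benzyloxy)methoxy]-5-[(tert-butyldimethylsilyl)oxy]cyclopentyl]heptanoate
Conditions: BnOCH2Cl, iPr2NEt, Bu4NI (cat.), CH2Cl2, rt
Reagents that add atoms: benzyl chloromethyl ether, ClCOCc1ccccc1
Why: alkylation of the free C11 hydroxyl with a reactive α-chloro ether and a hindered amine (acetal-type protection) is mild and installs a group that falls together with the C15 benzyl ether on hydrogenolysis.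

Step 16
Reactants: 23 methyl 7-[(1R,2R,3R,5R)-2-[(3S)-3-(benzyloxy)octyl]-3-[(benzyloxy)methoxy]-5-[(tert-butyldimethylsilyl)oxy]cyclopentyl]heptanoate
Product: 24 methyl 7-[(1R,2R,3R,5R)-2-[(3S)-3-(benzyloxy)octyl]-3-[(benzyloxy)methoxy]-5-hydroxycyclopentyl]heptanoate
Conditions: Bu4NF, THF, rt → 40 °C; NH4Cl (aq)
Reagents that add atoms: none
Why: fluoride-mediated desilylation removes the only silyl group in the molecule and frees the C9 hydroxyl, with the benzyl-type ethers inert and any partial ester cleavage harmless because the ester is hydrolysed next.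

Step 17
Reactants: 24 methyl 7-[(1R,2R,3R,5R)-2-[(3S)-3-(benzyloxy)octyl]-3-[(benzyloxy)methoxy]-5-hydroxycyclopentyl]heptanoate
Product: 25 7-[(1R,2R,3R,5R)-2-[(3S)-3-(benzyloxy)octyl]-3-[(benzyloxy)methoxy]-5-hydroxycyclopentyl]heptanoic acid
Conditions: LiOH, THF/MeOH/H2O, rt; then 1 M HCl to pH 4
Reagents that add atoms: lithium hydroxide, [Li+].[OH-]
Why: the methyl ester is saponified while C9 is still an alcohol, so no β-alkoxy ketone is ever exposed to base.

Step 18
Reactants: 25 7-[(1R,2R,3R,5R)-2-[(3S)-3-(benzyloxy)octyl]-3-[(benzyloxy)methoxy]-5-hydroxycyclopentyl]heptanoic acid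
Product: 26 7-[(1R,2R,3R)-2-[(3S)-3-(benzyloxy)octyl]-3-[(benzyloxy)methoxy]-5-oxocyclopentyl]heptanoic acid
Conditions: Dess–Martin periodinane, CH2Cl2, 0 °C → rt
Reagents that add atoms: none
Why: Dess–Martin oxidation of the secondary C9 alcohol tolerates the free carboxylic acid and gives the β-alkoxy cyclopentanone without base, so the C11 oxygen should not eliminate and C8 should not epimerise.

Step 19
Reactants: 26 7-[(1R,2R,3R)-2-[(3S)-3-(benzyloxy)octyl]-3-[(benzyloxy)methoxy]-5-oxocyclopentyl]heptanoic acid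
Product: 27 13,14-dihydro-PGE1 7-[(1R,2R,3R)-3-hydroxy-2-[(3S)-3-hydroxyoctyl]-5-oxocyclopentyl]heptanoic acid
Conditions: H2 (1 atm), Pd(OH)2/C, EtOAc, rt
Reagents that add atoms: none
Why: hydrogenolysis cleaves the C15 benzyl ether and the C11 benzyloxymethyl ether (whose hemiacetal loses formaldehyde) under neutral conditions, which suits a target that has no C=C bond and a β-hydroxy ketone sensitive to acid and base.

**Compound list**

1 | 9-methoxy-9-oxononanoic acid | COC(=O)CCCCCCCC(=O)O | starting material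
2 | (4S)-4-benzyl-1,3-oxazolidin-2-one | O=C1N[C@@H](Cc2ccccc2)CO1 | starting material
3 | 9-methoxy-9-oxononanoic pivalic anhydride | COC(=O)CCCCCCCC(=O)OC(=O)C(C)(C)C | intermediate
4 | methyl 9-[(4S)-4-benzyl-2-oxo-1,3-oxazolidin-3-yl]-9-oxononanoate | COC(=O)CCCCCCCC(=O)N1C(=O)OC[C@@H]1Cc1ccccc1 | intermediate
5 | 3-[(4-methoxybenzyl)oxy]propan-1-ol | COc1ccc(COCCCO)cc1 | starting material
6 | 3-[(4-methoxybenzyl)oxy]propanal | COc1ccc(COCCC=O)cc1 | intermediate
7 | dibutylboron (Z)-enolate of 4 | CCCCB(CCCC)O/C(=C\CCCCCCC(=O)OC)N1C(=O)OC[C@@H]1Cc1ccccc1 | intermediate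
8 | methyl (8S,9R)-8-{[(4S)-4-benzyl-2-oxo-1,3-oxazolidin-3-yl]carbonyl}-9-hydroxy-11-[(4-methoxybenzyl)oxy]undecanoate | COC(=O)CCCCCC[C@H](C(=O)N1C(=O)OC[C@@H]1Cc1ccccc1)[C@H](O)CCOCc1ccc(OC)cc1 | intermediate
9 | methyl (8S,9R)-8-{[(4S)-4-benzyl-2-oxo-1,3-oxazolidin-3-yl]carbonyl}-9-[(tert-butyldimethylsilyl)oxy]-11-[(4-methoxybenzyl)oxy]undecanoate | COC(=O)CCCCCC[C@H](C(=O)N1C(=O)OC[C@@H]1Cc1ccccc1)[C@H](O[Si](C)(C)C(C)(C)C)CCOCc1ccc(OC)cc1 | intermediate
10 | methyl (8R,9R)-9-[(tert-butyldimethylsilyl)oxy]-8-(hydroxymethyl)-11-[(4-methoxybenzyl)oxy]undecanoate | COC(=O)CCCCCC[C@H](CO)[C@H](O[Si](C)(C)C(C)(C)C)CCOCc1ccc(OC)cc1 | intermediate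
11 | methyl (8S,9R)-9-[(tert-butyldimethylsilyl)oxy]-8-formyl-11-[(4-methoxybenzyl)oxy]undecanoate | COC(=O)CCCCCC[C@H](C=O)[C@H](O[Si](C)(C)C(C)(C)C)CCOCc1ccc(OC)cc1 | intermediate
12 | (3S)-oct-1-en-3-ol | CCCCC[C@H](O)C=C | starting material
13 | {[(3S)-oct-1-en-3-yloxy]methyl}benzene | CCCCC[C@H](OCc1ccccc1)C=C | intermediate
14 | 9-[(3R)-3-(benzyloxy)octyl]-9-borabicyclo[3.3.1]nonane | CCCCC[C@H](OCc1ccccc1)CCB1C2CCCC1CCC2 | intermediate
15 | (3S)-3-(benzyloxy)octan-1-ol | CCCCC[C@H](OCc1ccccc1)CCO | intermediate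
16 | 5-{[(3S)-3-(benzyloxy)octyl]sulfanyl}-1-phenyl-1H-tetrazole | CCCCC[C@H](OCc1ccccc1)CCSc1nnnn1-c1ccccc1 | intermediate
17 | 5-{[(3S)-3-(benzyloxy)octyl]sulfonyl}-1-phenyl-1H-tetrazole | CCCCC[C@H](OCc1ccccc1)CCS(=O)(=O)c1nnnn1-c1ccccc1 | intermediate
18 | potassium α-sulfonyl carbanion of 17 | [K+].CCCCC[C@H](OCc1ccccc1)C[CH-]S(=O)(=O)c1nnnn1-c1ccccc1 | intermediate
19 | methyl (8R,9R)-8-[(1E,4S)-4-(benzyloxy)non-1-en-1-yl]-9-[(tert-butyldimethylsilyl)oxy]-11-[(4-methoxybenzyl)oxy]undecanoate | COC(=O)CCCCCC[C@H](/C=C/C[C@@H](OCc1ccccc1)CCCCC)[C@H](O[Si](C)(C)C(C)(C)C)CCOCc1ccc(OC)cc1 | intermediate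
20 | methyl (8R,9R)-8-[(1E,4S)-4-(benzyloxy)non-1-en-1-yl]-9-[(tert-butyldimethylsilyl)oxy]-11-hydroxyundecanoate | COC(=O)CCCCCC[C@H](/C=C/C[C@@H](OCc1ccccc1)CCCCC)[C@H](O[Si](C)(C)C(C)(C)C)CCO | intermediate
21 | methyl (8R,9R)-8-[(1E,4S)-4-(benzyloxy)non-1-en-1-yl]-9-[(tert-butyldimethylsilyl)oxy]-11-oxoundecanoate | COC(=O)CCCCCC[C@H](/C=C/C[C@@H](OCc1ccccc1)CCCCC)[C@H](O[Si](C)(C)C(C)(C)C)CC=O | intermediate
22 | methyl 7-[(1R,2R,3R,5R)-2-[(3S)-3-(benzyloxy)octyl]-5-[(tert-butyldimethylsilyl)oxy]-3-hydroxycyclopentyl]heptanoate | CCCCC[C@H](OCc1ccccc1)CC[C@H]1[C@H](O)C[C@@H](O[Si](C)(C)C(C)(C)C)[C@@H]1CCCCCCC(=O)OC | intermediate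
23 | methyl 7-[(1R,2R,3R,5R)-2-[(3S)-3-(benzyloxy)octyl]-3-[(benzyloxy)methoxy]-5-[(tert-butyldimethylsilyl)oxy]cyclopentyl]heptanoate | CCCCC[C@H](OCc1ccccc1)CC[C@H]1[C@H](OCOCc2ccccc2)C[C@@H](O[Si](C)(C)C(C)(C)C)[C@@H]1CCCCCCC(=O)OC | intermediate
24 | methyl 7-[(1R,2R,3R,5R)-2-[(3S)-3-(benzyloxy)octyl]-3-[(benzyloxy)methoxy]-5-hydroxycyclopentyl]heptanoate | CCCCC[C@H](OCc1ccccc1)CC[C@H]1[C@H](OCOCc2ccccc2)C[C@@H](O)[C@@H]1CCCCCCC(=O)OC | intermediate
25 | 7-[(1R,2R,3R,5R)-2-[(3S)-3-(benzyloxy)octyl]-3-[(benzyloxy)methoxy]-5-hydroxycyclopentyl]heptanoic acid | CCCCC[C@H](OCc1ccccc1)CC[C@H]1[C@H](OCOCc2ccccc2)C[C@@H](O)[C@@H]1CCCCCCC(=O)O | intermediate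
26 | 7-[(1R,2R,3R)-2-[(3S)-3-(benzyloxy)octyl]-3-[(benzyloxy)methoxy]-5-oxocyclopentyl]heptanoic acid | CCCCC[C@H](OCc1ccccc1)CC[C@H]1[C@H](OCOCc2ccccc2)CC(=O)[C@@H]1CCCCCCC(=O)O | intermediate
27 | 13,14-dihydro-PGE1, 7-[(1R,2R,3R)-3-hydroxy-2-[(3S)-3-hydroxyoctyl]-5-oxocyclopentyl]heptanoic acid | CCCCC[C@H](O)CC[C@H]1[C@H](O)CC(=O)[C@@H]1CCCCCCC(=O)O | target

**Step count and risks**

Total step count: 19. Longest linear sequence: 14 steps (steps 1, 3–6 and 11–19, from 9-methoxy-9-oxononanoic acid).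

Steps most likely to fail:

Step 14. The ketyl adds only slowly to an unactivated 1,2-disubstituted alkene, so coupling of two ketyls (pinacol dimerisation) or further reduction of the ketyl to the primary alcohol may overtake ring closure. A lesser risk is an eroded trans preference at C11. The fallback activates the alkene with a removable sulfonyl group at C13; it sets out from ether 13 and aldehyde 11 and returns at cyclopentanol 22. Radical addition of thiophenol to 13 (PhSH, azobisisobutyronitrile, 80 °C) gives the sulfide {[(3S)-3-(benzyloxy)octyl]sulfanyl}benzene F1. Oxidation ((NH4)6Mo7O24·4H2O, H2O2, EtOH) gives the sulfone {[(3S)-3-(benzyloxy)octyl]sulfonyl}benzene F2. Its lithio derivative (n-BuLi, THF, −78 °C) adds to 11 to give the β-hydroxy sulfone F3, which is dehydrated (MsCl, Et3N, then DBU) to the vinyl sulfone F4. DDQ then frees the C11 alcohol F5 and Dess–Martin oxidation gives the aldehyde F6. SmI2 with MeOH in THF at −78 °C should now close the same C11–C12 bond by ketyl addition to the electron-poor alkene, giving the sulfonyl cyclopentanol F7. Reductive desulfonylation (sodium amalgam Na(Hg), Na2HPO4, MeOH, −20 °C) then returns 22.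

Step 11. The sulfonyl carbanion may act as a base towards the α-branched aldehyde, leading to epimerisation at C8 or β-elimination of the silyloxy group, and the (E) preference may erode. The fallback reverses the polarity of the olefination; it sets out from alcohol 10 and alcohol 15 and returns at alkene 19. Mitsunobu thioetherification of 10 (1-phenyl-1H-tetrazole-5-thiol, PPh3, DIAD) gives the C12 sulfide F8, and molybdate/H2O2 oxidation gives the C12 sulfone F9. Dess–Martin oxidation of 15 gives (3S)-3-(benzyloxy)octanal F10. Julia–Kocienski coupling of the potassium derivative of F9 with F10 (KN(SiMe3)2, DME, −60 °C) then forms the same C12=C13 bond without an epimerisable aldehyde at C8.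

Step 5. Reduction of the hindered α-branched imide may stall, or the C1 methyl ester may be attacked, and the oxazolidinone ring may open instead of being released. The fallback leaves hydride chemistry; it sets out from imide 9 and returns at aldehyde 11, bypassing 10. Displacement of the auxiliary with lithium ethanethiolate (EtSH, n-BuLi, THF, 0 °C) gives the thioester F11. Fukuyama reduction (Et3SiH, Pd/C, acetone, rt) then gives 11 directly and should leave the methyl ester, the silyl ether and the PMB ether intact.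

Further compounds
F1 | step 14 | {[(3S)-3-(benzyloxy)octyl]sulfanyl}benzene | CCCCC[C@H](OCc1ccccc1)CCSc1ccccc1
F2 | step 14 | {[(3S)-3-(benzyloxy)octyl]sulfonyl}benzene | CCCCC[C@H](OCc1ccccc1)CCS(=O)(=O)c1ccccc1
F3 | step 14 | methyl (8R,9R)-8-[(4S)-4-(benzyloxy)-1-hydroxy-2-(phenylsulfonyl)nonyl]-9-[(tert-butyldimethylsilyl)oxy]-11-[(4-methoxybenzyl)oxy]undecanoate (mixture at the two new centres) | COC(=O)CCCCCC[C@H](C(O)C(C[C@@H](OCc1ccccc1)CCCCC)S(=O)(=O)c1ccccc1)[C@H](O[Si](C)(C)C(C)(C)C)CCOCc1ccc(OC)cc1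
F4 | step 14 | methyl (8R,9R)-8-[(4S)-4-(benzyloxy)-2-(phenylsulfonyl)non-1-en-1-yl]-9-[(tert-butyldimethylsilyl)oxy]-11-[(4-methoxybenzyl)oxy]undecanoate (alkene geometry not fixed) | COC(=O)CCCCCC[C@H](C=C(C[C@@H](OCc1ccccc1)CCCCC)S(=O)(=O)c1ccccc1)[C@H](O[Si](C)(C)C(C)(C)C)CCOCc1ccc(OC)cc1
F5 | step 14 | methyl (8R,9R)-8-[(4S)-4-(benzyloxy)-2-(phenylsulfonyl)non-1-en-1-yl]-9-[(tert-butyldimethylsilyl)oxy]-11-hydroxyundecanoate | COC(=O)CCCCCC[C@H](C=C(C[C@@H](OCc1ccccc1)CCCCC)S(=O)(=O)c1ccccc1)[C@H](O[Si](C)(C)C(C)(C)C)CCO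
F6 | step 14 | methyl (8R,9R)-8-[(4S)-4-(benzyloxy)-2-(phenylsulfonyl)non-1-en-1-yl]-9-[(tert-butyldimethylsilyl)oxy]-11-oxoundecanoate | COC(=O)CCCCCC[C@H](C=C(C[C@@H](OCc1ccccc1)CCCCC)S(=O)(=O)c1ccccc1)[C@H](O[Si](C)(C)C(C)(C)C)CC=O
F7 | step 14 | methyl 7-[(1R,2R,3R,5R)-2-[(3S)-3-(benzyloxy)-1-(phenylsulfonyl)octyl]-5-[(tert-butyldimethylsilyl)oxy]-3-hydroxycyclopentyl]heptanoate (both epimers at the sulfonyl carbon) | CCCCC[C@H](OCc1ccccc1)CC([C@H]1[C@H](O)C[C@@H](O[Si](C)(C)C(C)(C)C)[C@@H]1CCCCCCC(=O)OC)S(=O)(=O)c1ccccc1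
F8 | step 11 | methyl (8S,9R)-9-[(tert-butyldimethylsilyl)oxy]-11-[(4-methoxybenzyl)oxy]-8-{[(1-phenyl-1H-tetrazol-5-yl)sulfanyl]methyl}undecanoate | COC(=O)CCCCCC[C@H](CSc1nnnn1-c1ccccc1)[C@H](O[Si](C)(C)C(C)(C)C)CCOCc1ccc(OC)cc1
F9 | step 11 | methyl (8S,9R)-9-[(tert-butyldimethylsilyl)oxy]-11-[(4-methoxybenzyl)oxy]-8-{[(1-phenyl-1H-tetrazol-5-yl)sulfonyl]methyl}undecanoate | COC(=O)CCCCCC[C@H](CS(=O)(=O)c1nnnn1-c1ccccc1)[C@H](O[Si](C)(C)C(C)(C)C)CCOCc1ccc(OC)cc1
F10 | step 11 | (3S)-3-(benzyloxy)octanal | CCCCC[C@H](OCc1ccccc1)CC=O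
F11 | step 5 | methyl (8S,9R)-9-[(tert-butyldimethylsilyl)oxy]-8-[(ethylsulfanyl)carbonyl]-11-[(4-methoxybenzyl)oxy]undecanoate | COC(=O)CCCCCC[C@H](C(=O)SCC)[C@H](O[Si](C)(C)C(C)(C)C)CCOCc1ccc(OC)cc1
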